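(The readings come from a simulation with constants of no real substance, noise included.)

At early times target in the earlier runs grows in step with enzyme times time, so the first east reading gives a yield per unit of enzyme dose, a reading that carries the scatter.

| flask | starting material | protic impurity | enzyme | remark | time |
|---|---|---|---|---|---|
| south-east | 0.10 M | 1.2 mM | 10 µM | run made earlier |  |
| north-east | 0.10 M | 4 mM | 10 µM | run made earlier |  |
| east | 0.10 M | 5 mM | 28 µM | run made earlier |  |
| epsilon | 0.10 M | 1.50 mM | 40 µM |  | 20 min |
| eta | 0.10 M | 5.00 mM | 10 µM |  | 10 min |

- south-east (time / min: target / %): 0.667: 3.7; 2.00: 12.2; 3.00: 18.7; 5.00: 28.7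
- north-east (time / min: target / %): 1.33: 8.1; 2.50: 16.4; 4.00: 23.7; 5.00: 29.7
- east (time / min: target / %): 1.33: 22.2; 2.50: 40.2; 4.00: 59.7; 5.00: 70.2

(scatter of a reading: 0.5 percentage points)

* which one finishes higher in amount of target, in percent of the starting material charged ("neither" within 2 percentage points) (epsilon / eta / neither)
* amount of target at the end, in percent of the starting material charged, epsilon
* amount of target at the end, in percent of the starting material charged, eta

- the analysis behind the earlier runs scatters by 0.5 percentage points, standard deviation
- candidate steps: starting material + protic impurity -> quenched substrate; target + enzyme <-> isomer of the product + enzyme; starting material + enzyme -> target + enzyme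

Scaled to each recipe, that reading gives 0.596 for eta and 4.77 for epsilon. This is N, the number of charges of starting material that the enzyme dose turns over at the early rate. Eta, below one, should be read with starting material left, whereas epsilon, above one, should use it up after about 4.19 min and then stand with enzyme.

One number is not enough. The last east reading has N = 0.835 but shows 70.2 % of target, a shortfall of 13.3 % of the charge. My own reckoning treats this shortfall as a correction: target passes to its isomer at λ per unit of N, which costs λ/2 times N squared, so λ = 0.381. Eta then gives 52.8 %. By the same reckoning epsilon holds 81.0 % when starting material ends, and the remaining dose gives λ(N − 1) = 1.43. A one-way loss over that dose leaves 19.4 %, and the candidate step is reversible, so the reckoning puts epsilon between these two figures, a bracket that holds eta's figure and leaves open which flask finishes higher.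

The forecast, judging that “loss could reach about 10%”, gave 95 % for epsilon, above that bracket, 53 % for eta, and epsilon as the higher.

The flasks give 62.8 % for epsilon and 54.7 % for eta, so epsilon finishes higher.

    starting material + protic impurity → quenched substrate (k = 0.200 M⁻¹ s⁻¹)
    target + enzyme ⇌ isomer of the product + enzyme, rate k2*[enzyme]*[target] forward; the back reaction follows from the equilibrium constant (K = 0.570, k = 69.0 M⁻¹ s⁻¹)
    starting material + enzyme → target + enzyme, rate k3*[starting material]*[enzyme]/(1 + ([starting material]/Km3)) (3.80 mM, k = 3000 M⁻¹ s⁻¹)

Epsilon, at N = 4.77, holds 0 % starting material by 10.0 min, and from then on its target stays near 62.8 % beside 35.8 % of isomer. That level stands because isomer falls back to target: without the return, epsilon ends at 5.05 %. Eta read at 25 min has N = 1.49, above one, and that flask holds 0 % starting material and 65.9 % target.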